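**Plan** (labdane numbering, C1–C20, is used for all atom labels)
1. Retrosynthesis: cut the angelate C–O bond and C12–C13 (the Z-enoate arm); cut C4–C19 back to a 2β-O–CH2SnBu3 ether on a Δ3 ring A; cut C4–C5 and C9–C10 (rings A and B) back to an acyclic 1,5-enyne diene; cut C1–C2 back to a but-2-ynyl ether of a C5 carbinol.
2. Forward: the chain is built first (carboalumination, then a [2,3]-Wittig shift). Ring A and then ring B close in one gold-catalysed cascade. C2 is inverted, C19 is handed from O-2 to C4, and the Δ2 alkene, the angelate and the C13–C16 arm are finished last.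
3. Enabling feature: C4 lies two bonds from C2 in ring A. With a C3=C4 alkene and an axial 2β-oxygen, an O-bound CH2 carbanion reaches C4 through a five-membered transition state on the β-face. The C2–O bond is thus a temporary tether, and its oxygen ends as O-19.
4. Stereochemistry: one CBS reduction sets the C5 carbinol. It is relayed to C2 by the [2,3]-Wittig shift, from C2 to C5, C9 and C10 by the chair–chair cyclization, and, after oxidation–reduction at C2, to C4 by the suprafacial Wittig–Still shift.
5. Alkene geometry: the E alkenes come from syn-carboalumination and the [2,3] shift, 13Z from a Z-iodoenoate coupled with retention, and the angelate from angelic acid.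

Key step: step 12

Step 1
Reactants: 1 pent-4-ynoic acid
Product: 2 N-methoxy-N-methylpent-4-ynamide
Conditions: MeNH(OMe)·HCl, EDC·HCl, N-methylmorpholine, CH2Cl2, 0 °C → rt
Reagents that add atoms: N,O-dimethylhydroxylamine hydrochloride, CNOC.Cl
Why: Carbodiimide amide coupling gives the Weinreb amide, which will stop the organometallic addition of step 2 at the ketone stage.

Step 2
Reactants: 2 N-methoxy-N-methylpent-4-ynamide
Product: 3 2-methylhept-1-en-6-yn-3-one
Conditions: CH2=C(CH3)MgBr (excess), THF, −20 → 0 °C; aq. NH4Cl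
Reagents that add atoms: isopropenylmagnesium bromide, C=C(C)[Mg]Br
Why: Weinreb ketone synthesis, in which the chelated tetrahedral adduct collapses only on work-up so that one isopropenyl group adds (the excess covers the acidic alkyne C–H).

Step 3
Reactants: 3 2-methylhept-1-en-6-yn-3-one
Product: 4 (3S)-2-methylhept-1-en-6-yn-3-ol
Conditions: (R)-Me-CBS (cat.), catecholborane, toluene, −78 °C
Reagents that add atoms: none
Why: Corey–Bakshi–Shibata reduction, in which the α-branched alkenyl group acts as the large substituent so that the (R)-oxazaborolidine should give the (S)-carbinol (the future C5–O), while catecholborane at −78 °C leaves alkyne and alkene untouched.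

Step 4
Reactants: 4 (3S)-2-methylhept-1-en-6-yn-3-ol
Product: 6 (3S,6E)-2,6-dimethylnona-1,6-diene-3,9-diol, via alkenylalane 5 (not isolated)
Conditions: Me3Al, Cp2ZrCl2 (cat.), CH2Cl2, 0 °C → rt; then n-BuLi, THF, −78 °C; oxirane, −78 °C → rt; aq. work-up
Reagents that add atoms: trimethylaluminium, C[Al](C)C; oxirane, C1CO1
Why: Negishi zirconium-catalysed carboalumination adds CH3 (C17) and Al syn across the terminal alkyne to fix the E C8=C9 alkene, and the derived alanate opens oxirane to add C11–C12, the carbinol being carried as its aluminium alkoxide.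

Step 5
Reactants: 6 (3S,6E)-2,6-dimethylnona-1,6-diene-3,9-diol
Product: 8 (3S,6E)-9-chloro-2,6-dimethylnona-1,6-dien-3-ol, via primary mesylate 7 (not isolated)
Conditions: MsCl (1 equiv), 2,4,6-collidine, CH2Cl2, −20 °C; then LiCl, DMF, 50 °C
Reagents that add atoms: lithium chloride, [Li+].[Cl-]
Why: Selective sulfonylation of the primary alcohol and SN2 displacement by chloride leave the secondary allylic alcohol free and install a C12 handle that tolerates organolithiums at −78 °C and does not take part in the later cation cascade.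

Step 6
Reactants: 8 (3S,6E)-9-chloro-2,6-dimethylnona-1,6-dien-3-ol
Product: 9 (3S,6E)-3-(but-2-yn-1-yloxy)-9-chloro-2,6-dimethylnona-1,6-diene
Conditions: NaH, THF–DMF, 0 °C; 1-bromobut-2-yne, 0 °C → rt
Reagents that add atoms: 1-bromobut-2-yne, CC#CCBr
Why: Williamson ether synthesis with the reactive propargylic bromide, against which the primary alkyl chloride is a far slower electrophile.

Step 7
Reactants: 9 (3S,6E)-3-(but-2-yn-1-yloxy)-9-chloro-2,6-dimethylnona-1,6-diene
Product: 11 (4R,6E,10E)-13-chloro-6,10-dimethyl-4-(triethylsilyloxy)trideca-6,10-dien-2-yne, via lithium alkoxide 10 (not isolated)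
Conditions: n-BuLi, THF, −78 → −40 °C; then Et3SiCl, −78 °C → rt
Reagents that add atoms: chlorotriethylsilane, CC[Si](Cl)(CC)CC
Why: [2,3]-Wittig rearrangement of the propargylic carbanion through an envelope transition state (chain pseudo-equatorial, alkynyl exo) should form C1–C2, give the E C5=C10 alkene and transfer the (S) carbinol configuration to the new (R) propargylic carbinol at C2, whose alkoxide is silylated in the same flask.

Step 8
Reactants: 11 (4R,6E,10E)-13-chloro-6,10-dimethyl-4-(triethylsilyloxy)trideca-6,10-dien-2-yne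
Product: 13 12-chloro-13,14,15,16,19-pentanorlabda-3,7-dien-2α-ol, via bicyclic triethylsilyl ether 12 (not isolated)
Conditions: Ph3PAuNTf2 (cat.), CH2Cl2, −20 → 0 °C; then PPTS, MeOH, rt
Reagents that add atoms: none
Why: Alkyne-initiated cationic polyene cyclization under π-acid catalysis, in which gold activates the alkyne for 6-endo-dig attack by C5 (ring A) and the C10 cation is taken by C9 in a 6-endo-trig closure (ring B); the chair–chair transition state with the C2 silyloxy group equatorial should set C5, C9 and C10 (trans-decalin, 9α-H), proton loss from C7 ends the cascade, and protodeauration followed by mild methanolysis frees the 2α-alcohol.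

Step 9
Reactants: 13 12-chloro-13,14,15,16,19-pentanorlabda-3,7-dien-2α-ol
Product: 14 12-chloro-13,14,15,16,19-pentanorlabda-3,7-dien-2-one
Conditions: MnO2, CH2Cl2, rt
Reagents that add atoms: none
Why: Manganese dioxide oxidation of the allylic alcohol gives the enone and clears the C2 centre for inversion.

Step 10
Reactants: 14 12-chloro-13,14,15,16,19-pentanorlabda-3,7-dien-2-one
Product: 15 12-chloro-13,14,15,16,19-pentanorlabda-3,7-dien-2β-ol
Conditions: L-Selectride, THF, −78 °C; then NaOH, H2O2
Reagents that add atoms: none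
Why: 1,2-Reduction by a bulky borohydride, in which the β,β-disubstituted enone resists conjugate reduction and the axial C10 methyl blocks the β-face, so that hydride should add from the α-face and give the pseudoaxial 2β-alcohol.

Step 11
Reactants: 15 12-chloro-13,14,15,16,19-pentanorlabda-3,7-dien-2β-ol
Product: 16 12-chloro-2β-[(tributylstannyl)methoxy]-13,14,15,16,19-pentanorlabda-3,7-diene
Conditions: KH, 18-crown-6 (cat.), THF, 0 °C; Bu3SnCH2I, 0 °C → rt
Reagents that add atoms: tributyl(iodomethyl)stannane, CCCC[Sn](CI)(CCCC)CCCC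
Why: Williamson etherification of the potassium alkoxide places the future C19 on O-2, making the C2–O bond the temporary tether for the key step.

Step 12
Reactants: 16 12-chloro-2β-[(tributylstannyl)methoxy]-13,14,15,16,19-pentanorlabda-3,7-diene
Product: 18 12-chloro-13,14,15,16-tetranorlabda-2,7-dien-19-ol, via alkoxymethyllithium 17 (not isolated)
Conditions: n-BuLi, THF, −78 → −40 °C; then H2O
Reagents that add atoms: none
Why: Tin–lithium exchange gives the α-alkoxymethyllithium, which undergoes a concerted suprafacial [2,3]-sigmatropic shift in which C19 bonds to C4 while the C2–O bond breaks and the alkene moves to C2=C3. The closest known reaction type is the Wittig–Still rearrangement of (stannylmethyl) allyl ethers, here applied to a cyclohexenyl ether to form a quaternary carbon. No ring of the target is closed; the only ring is the five-centre envelope transition state C19–O–C2–C3–C4 on the β-face of ring A. C4 is controlled by the C2 carbinol: the pseudoaxial 2β-oxygen can only hand the CH2 group to the β-face, so the CH2OH group ends axial and cis to the C10 methyl and the C18 methyl ends equatorial. The step needs [2,3] shift over [1,2] shift and over protonation of the carbanion, which low temperature and the rigid trans-decalin (C2–O held parallel to the C3=C4 π system) should secure. The tether is cleaved in the same event, and its oxygen becomes O-19 of the target.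

Step 13
Reactants: 18 12-chloro-13,14,15,16-tetranorlabda-2,7-dien-19-ol
Product: 19 12-chloro-13,14,15,16-tetranorlabd-7-en-19-ol
Conditions: H2 (1 atm), RhCl(PPh3)3 (cat.), benzene–EtOH, rt
Reagents that add atoms: none
Why: Homogeneous hydrogenation with Wilkinson's catalyst should reduce the cis-disubstituted C2=C3 alkene left by the key step and spare the trisubstituted C7=C8 alkene and the C–Cl bond.

Step 14
Reactants: 19 12-chloro-13,14,15,16-tetranorlabd-7-en-19-ol; 20 angelic acid
Product: 22 12-chloro-13,14,15,16-tetranorlabd-7-en-19-yl (Z)-2-methylbut-2-enoate, via mixed anhydride 21 (not isolated)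
Conditions: 20, 2,4,6-Cl3C6H2COCl, Et3N, toluene, rt; then 19, toluene, 80 °C
Reagents that add atoms: none
Why: Yamaguchi-type mixed-anhydride esterification run without DMAP acylates the neopentyl alcohol and avoids the nucleophile-catalysed Z-to-E isomerization of the angelate to the tiglate.

Step 15
Reactants: 22 12-chloro-13,14,15,16-tetranorlabd-7-en-19-yl (Z)-2-methylbut-2-enoate
Product: 23 12-iodo-13,14,15,16-tetranorlabd-7-en-19-yl (Z)-2-methylbut-2-enoate
Conditions: NaI, butan-2-one, 80 °C
Reagents that add atoms: sodium iodide, [Na+].[I-]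
Why: Finkelstein halide exchange (SN2) turns the primary chloride into the iodide needed for zinc insertion.

Step 16
Reactants: 24 but-2-ynoic acid
Product: 25 (Z)-3-iodobut-2-enoic acid
Conditions: NaI, AcOH, 110 °C
Reagents that add atoms: sodium iodide, [Na+].[I-]
Why: Anti hydroiodination of the ynoic acid (conjugate addition of iodide, then protonation) gives the Z β-iodo acid.

Step 17
Reactants: 25 (Z)-3-iodobut-2-enoic acid; 26 2-(trimethylsilyl)ethanol
Product: 27 2-(trimethylsilyl)ethyl (Z)-3-iodobut-2-enoate
Conditions: EDC·HCl, DMAP (cat.), CH2Cl2, 0 °C → rt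
Reagents that add atoms: none
Why: Steglich-type carbodiimide esterification gives an ester that fluoride can cleave in the presence of the angelate.

Step 18
Reactants: 23 12-iodo-13,14,15,16-tetranorlabd-7-en-19-yl (Z)-2-methylbut-2-enoate; 27 2-(trimethylsilyl)ethyl (Z)-3-iodobut-2-enoate
Product: 29 2-(trimethylsilyl)ethyl (13Z)-19-[(Z)-2-methylbut-2-enoyloxy]labda-7,13-dien-15-oate, via alkylzinc iodide 28 (not isolated)
Conditions: 23, Zn dust, LiCl, THF, 40 °C; then 27, Pd2(dba)3 (cat.), SPhos (cat.), THF, rt
Reagents that add atoms: none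
Why: Zinc insertion into the primary iodide and Negishi sp3–sp2 coupling with retention of the vinyl iodide geometry form C12–C13 and set the 13Z alkene, the organozinc tolerating both esters.

Step 19
Reactants: 29 2-(trimethylsilyl)ethyl (13Z)-19-[(Z)-2-methylbut-2-enoyloxy]labda-7,13-dien-15-oate
Product: 30 (13Z)-19-[(Z)-2-methylbut-2-enoyloxy]labda-7,13-dien-15-oic acid
Conditions: TBAF, THF, 0 °C → rt; then dil. HCl
Reagents that add atoms: none
Why: Fluoride-induced β-elimination of the 2-(trimethylsilyl)ethyl ester frees the acid under conditions that should leave the angelate and both Z alkenes intact.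

**Compound list**
1 | pent-4-ynoic acid | C#CCCC(=O)O | starting material
2 | N-methoxy-N-methylpent-4-ynamide | C#CCCC(=O)N(C)OC | intermediate
3 | 2-methylhept-1-en-6-yn-3-one | C=C(C)C(=O)CCC#C | intermediate
4 | (3S)-2-methylhept-1-en-6-yn-3-ol | C=C(C)[C@@H](O)CCC#C | intermediate
5 | (E)-alkenyl(dimethyl)alane from 4, carried as its O-dimethylaluminium alkoxide | C=C(C)[C@@H](O[Al](C)C)CC/C(C)=C/[Al](C)C | intermediate
6 | (3S,6E)-2,6-dimethylnona-1,6-diene-3,9-diol | C=C(C)[C@@H](O)CC/C(C)=C/CCO | intermediate
7 | (3E,7S)-7-hydroxy-4,8-dimethylnona-3,8-dien-1-yl methanesulfonate | C=C(C)[C@@H](O)CC/C(C)=C/CCOS(C)(=O)=O | intermediate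
8 | (3S,6E)-9-chloro-2,6-dimethylnona-1,6-dien-3-ol | C=C(C)[C@@H](O)CC/C(C)=C/CCCl | intermediate
9 | (3S,6E)-3-(but-2-yn-1-yloxy)-9-chloro-2,6-dimethylnona-1,6-diene | C=C(C)[C@@H](OCC#CC)CC/C(C)=C/CCCl | intermediate
10 | lithium (4R,6E,10E)-13-chloro-6,10-dimethyltrideca-6,10-dien-2-yn-4-olate | CC#C[C@H](O[Li])C/C(C)=C/CC/C(C)=C/CCCl | intermediate
11 | (4R,6E,10E)-13-chloro-6,10-dimethyl-4-(triethylsilyloxy)trideca-6,10-dien-2-yne | CC#C[C@H](O[Si](CC)(CC)CC)C/C(C)=C/CC/C(C)=C/CCCl | intermediate
12 | 12-chloro-2α-(triethylsilyloxy)-13,14,15,16,19-pentanorlabda-3,7-diene (trans-decalin, 5α-H, 9α-H, 10β-CH3) | CC1=C[C@H](O[Si](CC)(CC)CC)C[C@]2(C)[C@@H](CCCl)C(C)=CC[C@@H]12 | intermediate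
13 | 12-chloro-13,14,15,16,19-pentanorlabda-3,7-dien-2α-ol | CC1=C[C@H](O)C[C@]2(C)[C@@H](CCCl)C(C)=CC[C@@H]12 | intermediate
14 | 12-chloro-13,14,15,16,19-pentanorlabda-3,7-dien-2-one | CC1=CC(=O)C[C@]2(C)[C@@H](CCCl)C(C)=CC[C@@H]12 | intermediate
15 | 12-chloro-13,14,15,16,19-pentanorlabda-3,7-dien-2β-ol | CC1=C[C@@H](O)C[C@]2(C)[C@@H](CCCl)C(C)=CC[C@@H]12 | intermediate
16 | 12-chloro-2β-[(tributylstannyl)methoxy]-13,14,15,16,19-pentanorlabda-3,7-diene | CC1=C[C@@H](OC[Sn](CCCC)(CCCC)CCCC)C[C@]2(C)[C@@H](CCCl)C(C)=CC[C@@H]12 | intermediate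
17 | [(12-chloro-13,14,15,16,19-pentanorlabda-3,7-dien-2β-yl)oxy]methyllithium | CC1=C[C@@H](OC[Li])C[C@]2(C)[C@@H](CCCl)C(C)=CC[C@@H]12 | intermediate
18 | 12-chloro-13,14,15,16-tetranorlabda-2,7-dien-19-ol (4α-CH3, 4β-CH2OH) | OC[C@@]1(C)C=CC[C@]2(C)[C@@H](CCCl)C(C)=CC[C@@H]12 | intermediate
19 | 12-chloro-13,14,15,16-tetranorlabd-7-en-19-ol | OC[C@@]1(C)CCC[C@]2(C)[C@@H](CCCl)C(C)=CC[C@@H]12 | intermediate
20 | angelic acid, (Z)-2-methylbut-2-enoic acid | C/C=C(/C)C(=O)O | starting material
21 | (Z)-2-methylbut-2-enoic 2,4,6-trichlorobenzoic anhydride | C/C=C(/C)C(=O)OC(=O)c1c(Cl)cc(Cl)cc1Cl | intermediate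
22 | 12-chloro-13,14,15,16-tetranorlabd-7-en-19-yl (Z)-2-methylbut-2-enoate | C/C=C(/C)C(=O)OC[C@@]1(C)CCC[C@]2(C)[C@@H](CCCl)C(C)=CC[C@@H]12 | intermediate
23 | 12-iodo-13,14,15,16-tetranorlabd-7-en-19-yl (Z)-2-methylbut-2-enoate | C/C=C(/C)C(=O)OC[C@@]1(C)CCC[C@]2(C)[C@@H](CCI)C(C)=CC[C@@H]12 | intermediate
24 | but-2-ynoic acid | CC#CC(=O)O | starting material
25 | (Z)-3-iodobut-2-enoic acid | C/C(I)=C/C(=O)O | intermediate
26 | 2-(trimethylsilyl)ethanol | C[Si](C)(C)CCO | starting material
27 | 2-(trimethylsilyl)ethyl (Z)-3-iodobut-2-enoate | C/C(I)=C/C(=O)OCC[Si](C)(C)C | intermediate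
28 | alkylzinc iodide from 23 (zinc on C12) | C/C=C(/C)C(=O)OC[C@@]1(C)CCC[C@]2(C)[C@@H](CC[Zn]I)C(C)=CC[C@@H]12 | intermediate
29 | 2-(trimethylsilyl)ethyl (13Z)-19-[(Z)-2-methylbut-2-enoyloxy]labda-7,13-dien-15-oate | C/C=C(/C)C(=O)OC[C@@]1(C)CCC[C@]2(C)[C@@H](CC/C(C)=C\C(=O)OCC[Si](C)(C)C)C(C)=CC[C@@H]12 | intermediate
30 | (13Z)-19-[(Z)-2-methylbut-2-enoyloxy]labda-7,13-dien-15-oic acid | C/C=C(/C)C(=O)OC[C@@]1(C)CCC[C@]2(C)[C@@H](CC/C(C)=C\C(=O)O)C(C)=CC[C@@H]12 | target

**Step count**
Total: 19 steps. Longest linear sequence: 17 steps (1–15, 18, 19); steps 16–17 are a two-step side branch.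

**Steps most likely to fail**

Step 8 (gold-catalysed bicyclization). The terminating proton loss from the C8 cation may go toward C17 (exocyclic alkene) instead of C7, or the cyclopropyl-gold carbene may collapse before the second ring closes. The fallback uses the exocyclic product instead of discarding it. From 11, the same cyclization and methanolysis would give 12-chloro-13,14,15,16,19-pentanorlabda-3,8(17)-dien-2α-ol F1. A cobalt-hydride hydrogen-atom-transfer isomerization (Co(salen)Cl cat., PhSiH3, benzene, rt) should then move the 1,1-disubstituted alkene one position into the ring on the less hindered C7 side, which returns to 13.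

Step 12 (Wittig–Still shift). On the β-face the C10 methyl is syn-axial to both the C2–O bond and the forming C4–C19 bond. The [2,3] shift may therefore be slow enough for a [1,2] shift or protonation of the carbanion to compete. The fallback is a neutral thermal delivery of C19 from the same oxygen. From 15, heating with N,N-dimethylformamide dimethyl acetal (xylene, 140 °C) should form the alkoxy(dimethylamino)carbene, whose [2,3] shift gives 12-chloro-N,N-dimethyl-13,14,15,16-tetranorlabda-2,7-dien-19-amide F2. Cp2Zr(H)Cl (THF, rt) should reduce the amide to 12-chloro-13,14,15,16-tetranorlabda-2,7-dien-19-al F3, and NaBH4 (MeOH, 0 °C) returns to 18.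

Step 7 ([2,3]-Wittig shift). Leakage through the alkynyl-endo transition state, or E/Z leakage, would transfer the C5 configuration to C2 incompletely and erode the enantiopurity of everything downstream. The fallback sets C2 by a reagent instead of by chirality transfer. From 9, the rearrangement is quenched with water to give (4R,6E,10E)-13-chloro-6,10-dimethyltrideca-6,10-dien-2-yn-4-ol F4 of whatever enantiopurity. MnO2 (CH2Cl2, rt) gives (6E,10E)-13-chloro-6,10-dimethyltrideca-6,10-dien-2-yn-4-one F5. Noyori asymmetric transfer hydrogenation ((R,R)-TsDPEN–Ru(p-cymene), i-PrOH, rt) should return F4 with the (R) carbinol set by the catalyst, and Et3SiCl with imidazole (DMF) gives 11.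

**Further compounds**
F1 | step 8 | 12-chloro-13,14,15,16,19-pentanorlabda-3,8(17)-dien-2α-ol | CC1=C[C@H](O)C[C@]2(C)[C@@H](CCCl)C(=C)CC[C@@H]12
F2 | step 12 | 12-chloro-N,N-dimethyl-13,14,15,16-tetranorlabda-2,7-dien-19-amide | CN(C)C(=O)[C@@]1(C)C=CC[C@]2(C)[C@@H](CCCl)C(C)=CC[C@@H]12
F3 | step 12 | 12-chloro-13,14,15,16-tetranorlabda-2,7-dien-19-al | O=C[C@@]1(C)C=CC[C@]2(C)[C@@H](CCCl)C(C)=CC[C@@H]12
F4 | step 7 | (4R,6E,10E)-13-chloro-6,10-dimethyltrideca-6,10-dien-2-yn-4-ol | CC#C[C@H](O)C/C(C)=C/CC/C(C)=C/CCCl
F5 | step 7 | (6E,10E)-13-chloro-6,10-dimethyltrideca-6,10-dien-2-yn-4-one | CC#CC(=O)C/C(C)=C/CC/C(C)=C/CCCl
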